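Ring A is disconnected into three pieces: a methoxy(1,2-dimethoxyvinyl)carbene complex of Cr(CO)5, one of its CO ligands and a silylated propargyl alcohol. A Dötz benzannulation joins them in one operation, forming C5–C6, C4a–C8a and C8–C8a (flavone numbering) and closing the benzene ring with all five substituents in place. It exploits the hydroquinone monoether pattern of ring A: C8a–O1 para to C6–OMe, methoxy groups on C7 and C8 between them, hydrogen on C5 and the future C4 on C4a. The phenol is then capped, the benzylic carbon is raised to the aldehyde, and ring C is closed by aldol addition of an α-methoxy ketone, oxidation and acid cyclodehydration.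

Key step: step 2

Remark: 2-methoxy-1-(4-methoxyphenyl)ethanone and geometrically pure (Z)-1,2-dimethoxyethene are taken as purchasable.

Step 1
Reactants: 1 (Z)-1,2-dimethoxyethene; 2 chromium hexacarbonyl Cr(CO)6
Product: 5 pentacarbonyl[(Z)-1,2-dimethoxyvinyl(methoxy)carbene]chromium, via (Z)-1,2-dimethoxyvinyllithium 3 (not isolated), via lithium acylchromate 4 (not isolated)
Conditions: t-BuLi, THF, −78 °C; Cr(CO)6, −78 °C to rt; then Me3OBF4, CH2Cl2, 0 °C
Reagents that add atoms: trimethyloxonium tetrafluoroborate, C[O+](C)C.F[B-](F)(F)F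
Why: Fischer carbene synthesis: the enol ether is lithiated at its α-carbon with retention of the Z geometry, the vinyllithium adds to a CO ligand, and the Meerwein salt O-methylates the acylchromate; the low temperature should keep the lithium compound from eliminating LiOMe.

Step 2
Reactants: 5 pentacarbonyl[(Z)-1,2-dimethoxyvinyl(methoxy)carbene]chromium; 6 tert-butyldimethyl(prop-2-yn-1-yloxy)silane
Product: 8 6-[(tert-butyldimethylsilyloxy)methyl]-2,3,4-trimethoxyphenol, via tricarbonylchromium arene complex 7 (not isolated)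
Conditions: 6 (1.5 equiv), THF (0.05 M), 50 °C, argon; then air, Et2O, daylight, rt
Reagents that add atoms: none
Why: Proposed new method: thermal loss of one CO from 5 should let alkyne 6 insert into the Cr=C bond with its CH carbon bonded to the carbene carbon (C5–C6 in flavone numbering), CO insertion should give an η4-vinylketene complex (C4a–C8a), and the ketene carbon should close onto the methoxy-bearing β-carbon of the dimethoxyvinyl group (C8–C8a) before tautomerisation to the Cr(CO)3-bound phenol 7, from which air frees 8. The closest known reaction type is the Dötz benzannulation of alkenyl(methoxy)carbene complexes of zerovalent chromium with terminal alkynes to 4-methoxyphenols; a 1,2-dialkoxyalkenyl carbene has not been shown in it. Ring A closes by 6π electrocyclisation of the metal-bound dienylketene. No stereocentre is formed. The step needs the regiochemistry that puts the silyloxymethyl group next to the CO-derived carbon C8a, secured by the steric difference between H and CH2OSi at the alkyne, and it needs CO insertion to outrun CO-free closure to five-membered rings, which the methoxycarbene on chromium, THF as solvent and the inductive pull of the α-methoxy group should favour. The Z geometry of 5 holds the β-methoxy group trans to the carbene carbon, so that only hydrogen points into the closing ring.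

Step 3
Reactants: 8 6-[(tert-butyldimethylsilyloxy)methyl]-2,3,4-trimethoxyphenol
Product: 9 tert-butyl{[2-(methoxymethoxy)-3,4,5-trimethoxyphenyl]methoxy}dimethylsilane
Conditions: MOMCl, i-Pr2NEt, CH2Cl2, 0 °C to 40 °C
Reagents that add atoms: chloromethyl methyl ether, COCCl
Why: O-alkylation of the phenol (Williamson-type ether formation) should cap the oxidation-prone hydroquinone monoether before any oxidant is used.

Step 4
Reactants: 9 tert-butyl{[2-(methoxymethoxy)-3,4,5-trimethoxyphenyl]methoxy}dimethylsilane
Product: 10 [2-(methoxymethoxy)-3,4,5-trimethoxyphenyl]methanol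
Conditions: Bu4NF, AcOH, THF, 0 °C to rt
Reagents that add atoms: none
Why: Fluoride-driven cleavage of the silyl ether, buffered by acetic acid, should leave the acetal and the methyl ethers untouched.

Step 5
Reactants: 10 [2-(methoxymethoxy)-3,4,5-trimethoxyphenyl]methanol
Product: 11 2-(methoxymethoxy)-3,4,5-trimethoxybenzaldehyde
Conditions: MnO2 (activated, excess), CH2Cl2, rt
Reagents that add atoms: none
Why: MnO2 oxidation of an activated benzylic alcohol should stop cleanly at the aldehyde.

Step 6
Reactants: 11 2-(methoxymethoxy)-3,4,5-trimethoxybenzaldehyde; 12 2-methoxy-1-(4-methoxyphenyl)ethanone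
Product: 15 3-hydroxy-2-methoxy-3-[2-(methoxymethoxy)-3,4,5-trimethoxyphenyl]-1-(4-methoxyphenyl)propan-1-one as a mixture of racemic diastereomers, via lithium enolate 13 (not isolated), via lithium aldolate 14 (not isolated)
Conditions: 12, LiN(SiMe3)2, THF, −78 °C; then 11, −78 °C; AcOH quench at −78 °C
Reagents that add atoms: none
Why: Directed aldol addition of the preformed lithium enolate to a non-enolisable aldehyde; the two new stereocentres (future C3 and C4) form without control, which is harmless because steps 7 and 8 remove both.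

Step 7
Reactants: 15 3-hydroxy-2-methoxy-3-[2-(methoxymethoxy)-3,4,5-trimethoxyphenyl]-1-(4-methoxyphenyl)propan-1-one
Product: 16 2-methoxy-1-[2-(methoxymethoxy)-3,4,5-trimethoxyphenyl]-3-(4-methoxyphenyl)propane-1,3-dione (racemic)
Conditions: Dess–Martin periodinane, CH2Cl2, rt
Reagents that add atoms: none
Why: Dess–Martin oxidation should turn the β-hydroxy ketone into the 1,3-diketone under neutral conditions that do not provoke a retro-aldol; the benzylic stereocentre is removed and the remaining one is labile and irrelevant.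

Step 8
Reactants: 16 2-methoxy-1-[2-(methoxymethoxy)-3,4,5-trimethoxyphenyl]-3-(4-methoxyphenyl)propane-1,3-dione
Product: 19 auranetin [3,6,7,8-tetramethoxy-2-(4-methoxyphenyl)-4H-chromen-4-one], via phenol diketone 17 (not isolated), via cyclic hemiketal 18 (not isolated)
Conditions: HCl (cat.), MeOH, 60 °C
Reagents that add atoms: none
Why: Acid methanolysis should remove the methoxymethyl acetal, after which the free phenol adds to the anisoyl carbonyl and water is lost, the classical cyclodehydration of an o-hydroxyaryl 1,3-diketone to a flavone; no stereocentre remains.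

Compound list
1 | (Z)-1,2-dimethoxyethene | CO/C=C\OC | starting material
2 | chromium hexacarbonyl, Cr(CO)6 | [Cr].[C-]#[O+].[C-]#[O+].[C-]#[O+].[C-]#[O+].[C-]#[O+].[C-]#[O+] | starting material
3 | (Z)-1,2-dimethoxyvinyllithium (Li trans to the 2-methoxy group) | [Li]/C(OC)=C/OC | intermediate
4 | lithium pentacarbonyl[(Z)-2,3-dimethoxyacryloyl]chromate | [Li+].[O-]C(=[Cr])/C(OC)=C/OC.[C-]#[O+].[C-]#[O+].[C-]#[O+].[C-]#[O+].[C-]#[O+] | intermediate
5 | pentacarbonyl[(Z)-1,2-dimethoxyvinyl(methoxy)carbene]chromium (β-methoxy trans to the carbene carbon) | COC(=[Cr])/C(OC)=C/OC.[C-]#[O+].[C-]#[O+].[C-]#[O+].[C-]#[O+].[C-]#[O+] | intermediate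
6 | tert-butyldimethyl(prop-2-yn-1-yloxy)silane | C#CCO[Si](C)(C)C(C)(C)C | starting material
7 | tricarbonyl{η6-6-[(tert-butyldimethylsilyloxy)methyl]-2,3,4-trimethoxyphenol}chromium | COc1cc(CO[Si](C)(C)C(C)(C)C)c(O)c(OC)c1OC.[Cr].[C-]#[O+].[C-]#[O+].[C-]#[O+] | intermediate
8 | 6-[(tert-butyldimethylsilyloxy)methyl]-2,3,4-trimethoxyphenol | COc1cc(CO[Si](C)(C)C(C)(C)C)c(O)c(OC)c1OC | intermediate
9 | tert-butyl{[2-(methoxymethoxy)-3,4,5-trimethoxyphenyl]methoxy}dimethylsilane | COCOc1c(CO[Si](C)(C)C(C)(C)C)cc(OC)c(OC)c1OC | intermediate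
10 | [2-(methoxymethoxy)-3,4,5-trimethoxyphenyl]methanol | COCOc1c(CO)cc(OC)c(OC)c1OC | intermediate
11 | 2-(methoxymethoxy)-3,4,5-trimethoxybenzaldehyde | COCOc1c(C=O)cc(OC)c(OC)c1OC | intermediate
12 | 2-methoxy-1-(4-methoxyphenyl)ethanone | COCC(=O)c1ccc(OC)cc1 | starting material
13 | lithium (Z)-2-methoxy-1-(4-methoxyphenyl)ethen-1-olate | [Li]O/C(=C\OC)c1ccc(OC)cc1 | intermediate
14 | lithium aldolate of 15 (mixture of racemic diastereomers) | COCOc1c(C(O[Li])C(OC)C(=O)c2ccc(OC)cc2)cc(OC)c(OC)c1OC | intermediate
15 | 3-hydroxy-2-methoxy-3-[2-(methoxymethoxy)-3,4,5-trimethoxyphenyl]-1-(4-methoxyphenyl)propan-1-one (mixture of racemic diastereomers) | COCOc1c(C(O)C(OC)C(=O)c2ccc(OC)cc2)cc(OC)c(OC)c1OC | intermediate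
16 | 2-methoxy-1-[2-(methoxymethoxy)-3,4,5-trimethoxyphenyl]-3-(4-methoxyphenyl)propane-1,3-dione (racemic) | COCOc1c(C(=O)C(OC)C(=O)c2ccc(OC)cc2)cc(OC)c(OC)c1OC | intermediate
17 | 1-(2-hydroxy-3,4,5-trimethoxyphenyl)-2-methoxy-3-(4-methoxyphenyl)propane-1,3-dione (racemic) | COc1ccc(C(=O)C(OC)C(=O)c2cc(OC)c(OC)c(OC)c2O)cc1 | intermediate
18 | 2-hydroxy-3,6,7,8-tetramethoxy-2-(4-methoxyphenyl)chroman-4-one (mixture of racemic diastereomers) | COc1ccc(C2(O)Oc3c(OC)c(OC)c(OC)cc3C(=O)C2OC)cc1 | intermediate
19 | auranetin, 3,6,7,8-tetramethoxy-2-(4-methoxyphenyl)-4H-chromen-4-one (no stereocentre) | COc1ccc(-c2oc3c(OC)c(OC)c(OC)cc3c(=O)c2OC)cc1 | target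

Total step count: 8. Longest linear sequence: 8 steps (1 to 19; ketone 12 is bought).

Steps most likely to fail

1. Step 2 (Proposed new method). Alkyne insertion may be slow for this donor-stabilised carbene. CO insertion may be outrun by CO-free closure to five-membered rings or by alkyne oligomerisation. The hydroquinone monoether may be over-oxidised during decomplexation. The fallback uses known chemistry, sets out from alkyne 6 and comes back to the route at phenol 8. Radical hydrostannylation of 6 (Bu3SnH, AIBN, 80 °C) should give (E)-tert-butyldimethyl{[3-(tributylstannyl)prop-2-en-1-yl]oxy}silane F1. Tin–lithium exchange (n-BuLi, THF, −78 °C) gives (E)-3-(tert-butyldimethylsilyloxy)prop-1-enyllithium F2. It adds to one carbonyl group of purchasable dimethyl squarate F3 to give the lithium alkoxide F4. Methylation in the flask with MeOTf gives 4-[(E)-3-(tert-butyldimethylsilyloxy)prop-1-enyl]-2,3,4-trimethoxycyclobut-2-en-1-one F5. Heating F5 in toluene at 110 °C should open the four-membered ring (methoxy outward) to the same kind of dienylketene, which closes by 6π electrocyclisation and tautomerises to 8. This is the known thermal ring expansion of 4-alkenyl-4-alkoxycyclobutenones to hydroquinone monoethers.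

2. Step 1. The vinyllithium may undergo anti-β-elimination of LiOMe, or lose its alkene geometry, before it is captured by Cr(CO)6. The fallback avoids any vinyllithium, sets out from 1 and 2 and comes back at carbene complex 5. Acylation of 1 with oxalyl chloride (0 °C to rt) should give (Z)-3,4-dimethoxy-2-oxobut-3-enoyl chloride F6. On heating to 120 °C it loses CO to give (Z)-2,3-dimethoxyacryloyl chloride F7, by the known route from enol ethers to 3-alkoxyacryloyl chlorides. Reduction of 2 with C8K (THF, −78 °C to rt) gives K2Cr(CO)5 F8. F8 and F7 give potassium pentacarbonyl[(Z)-2,3-dimethoxyacryloyl]chromate F9, which Me3OBF4 methylates to 5.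

3. Step 6. The aldol addition may reverse on warming or work-up, and addition to the hindered, electron-rich aldehyde may be slow enough for enolate self-condensation to compete. The fallback replaces the reversible addition by an irreversible acylation, sets out from aldehyde 11 and comes back at diketone 16, so that step 7 is no longer needed. Pinnick oxidation of 11 (NaClO2, NaH2PO4, 2-methyl-2-butene, t-BuOH/H2O) gives 2-(methoxymethoxy)-3,4,5-trimethoxybenzoic acid F10. 1,1'-Carbonyldiimidazole in THF gives 1H-imidazol-1-yl[2-(methoxymethoxy)-3,4,5-trimethoxyphenyl]methanone F11. Claisen-type C-acylation of two equivalents of enolate 13 with F11 at −78 °C should give 16 directly.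

Further compounds
F1 | step 2 | (E)-tert-butyldimethyl{[3-(tributylstannyl)prop-2-en-1-yl]oxy}silane | CCCC[Sn](CCCC)(CCCC)/C=C/CO[Si](C)(C)C(C)(C)C
F2 | step 2 | (E)-3-(tert-butyldimethylsilyloxy)prop-1-enyllithium | [Li]/C=C/CO[Si](C)(C)C(C)(C)C
F3 | step 2 | dimethyl squarate, 3,4-dimethoxycyclobut-3-ene-1,2-dione | COC1=C(OC)C(=O)C1=O
F4 | step 2 | lithium 1-[(E)-3-(tert-butyldimethylsilyloxy)prop-1-enyl]-2,3-dimethoxy-4-oxocyclobut-2-en-1-olate (racemic) | COC1=C(OC)C(O[Li])(/C=C/CO[Si](C)(C)C(C)(C)C)C1=O
F5 | step 2 | 4-[(E)-3-(tert-butyldimethylsilyloxy)prop-1-enyl]-2,3,4-trimethoxycyclobut-2-en-1-one (racemic) | COC1=C(OC)C(OC)(/C=C/CO[Si](C)(C)C(C)(C)C)C1=O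
F6 | step 1 | (Z)-3,4-dimethoxy-2-oxobut-3-enoyl chloride | CO/C=C(\OC)C(=O)C(=O)Cl
F7 | step 1 | (Z)-2,3-dimethoxyacryloyl chloride | CO/C=C(\OC)C(=O)Cl
F8 | step 1 | dipotassium pentacarbonylchromate, K2Cr(CO)5 | [K+].[K+].[Cr-2].[C-]#[O+].[C-]#[O+].[C-]#[O+].[C-]#[O+].[C-]#[O+]
F9 | step 1 | potassium pentacarbonyl[(Z)-2,3-dimethoxyacryloyl]chromate | [K+].[O-]C(=[Cr])/C(OC)=C/OC.[C-]#[O+].[C-]#[O+].[C-]#[O+].[C-]#[O+].[C-]#[O+]
F10 | step 6 | 2-(methoxymethoxy)-3,4,5-trimethoxybenzoic acid | COCOc1c(C(=O)O)cc(OC)c(OC)c1OC
F11 | step 6 | 1H-imidazol-1-yl[2-(methoxymethoxy)-3,4,5-trimethoxyphenyl]methanone | COCOc1c(C(=O)n2ccnc2)cc(OC)c(OC)c1OC
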